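The leftover followed here is the reagent of the summer flask. Taking one reagent per product, an assumption because no run measures it, the reagent remainder, one minus conversion over equivalents charged, is 97.5% at 10% conversion.

| setting | summer | dusk | flask |
|---|---|---|---|
| starting material | 0.50 M | 0.50 M | 0.50 M |
| reagent | 4 equiv | 4 equiv | 4.00 equiv |
| free catalyst | 0.05 mol% | 0.05 mol% | 0.05 mol% |
| added ligand | 0.13 mM | 0.065 mM | 0.13 mM |
| remark | the very flask that is asked about, followed so far | run made earlier |  |

| run | time / h | product / % | starting material / % |
|---|---|---|---|
| summer | 0.667 | 2.6 | 95.7 |
| summer | 2.00 | 11.1 | 87.4 |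
| summer | 4.00 | 19.2 | 82.6 |
| summer | 6.00 | 25.3 | 74.3 |
| dusk | 6.00 | 27.3 | 74.5 |
| dusk | 15.0 | 50.7 | 49.6 |
| dusk | 30.0 | 78.7 | 21.7 |
| dusk | 50.0 | 97.4 | 3.4 |

(standard deviation of a reading: 1 percentage point)

- apparent order in reagent when 10% of the starting material are converted (percent change of the rate of making product for one percent more reagent charged)

My own bracket has first order as its upper bound, if reagent enters one step of each turnover, and zeroth order as its lower bound, if the catalyst does not wait for reagent. The dusk flask, with the same equivalents, is the place to tighten it: each tenth of conversion costs the same 2.50% of the reagent, so its remainder reckons to 75.8% by 50.0 h. First order in reagent, other things equal, would lower its rate to that fraction. Yet its pseudo-first-order constant in starting material rises from 0.0491 h⁻¹ over the first 6.00 h to 0.0927 h⁻¹ over the last interval. That is a factor of 1.89 as read from the dusk readings, larger than the 1.32 the remainder spans, and it runs upward while the remainder falls, so these readings do not separate the reagent from whatever else moves the rate, and the bracket stays as it was.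

The forecast of 0.6 lies inside it, and its author writes: “I therefore guess a fractional order with wide bounds”.

The summer flask gives 0.76, also inside the bracket.

    reagent + free catalyst → catalyst intermediate A (k = 89.0 M⁻¹ h⁻¹)
    starting material + catalyst intermediate A → catalyst intermediate B (k = 760 M⁻¹ h⁻¹)
    catalyst intermediate B ⇌ free catalyst + product (K = 0.190 M, k = 5300 h⁻¹)
    free catalyst + added ligand ⇌ idle complex (K = 2900 M⁻¹, k = 330 M⁻¹ h⁻¹)

At 0.200 d, free catalyst holds 42.7% of the catalyst in the flask asked about. With 4.9% of the starting material left at 2.00 d, the reagent remainder of that flask reckons to 76.2%, and its reagent stands at 76%. At full conversion the remainder reckons to 75.0%, and at 20.0 d the reagent of that flask stands at 75.0%.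

The runs are calculated from invented constants; scatter was added.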